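I decided to judge these flasks by how the partner was spent, not by how the substrate was.

| flask | substrate | partner | remark | time |
|---|---|---|---|---|
| Sunday's | 0.10 M | 0.15 M | run made earlier |  |
| Thursday's | 0.10 M | 0.075 M | run made earlier |  |
| Tuesday's | 0.10 M | 0.11 M | run made earlier |  |
| teal | 0.10 M | 0.150 M | everything together at the start | 15 min |
| blue | 0.10 M | 0.150 M (fed, over 10 min) | all else is in the flask from the start; the feed brings no volume worth counting | 15 min |
| green | 0.10 M (fed, over 10 min) | 0.150 M | all else is in the flask from the start; the feed brings no volume worth counting | 15 min |

| Sunday's: time / min | Sunday's: target / % | Thursday's: time / min | Thursday's: target / % | Tuesday's: time / min | Tuesday's: target / % |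
|---|---|---|---|---|---|
| 1.33 | 12.8 | 1.50 | 10.3 | 4.00 | 32.7 |
| 2.50 | 25.9 | 5.00 | 30.9 | 8.00 | 41.4 |
| 4.00 | 35.7 | 8.00 | 34.5 | 10.0 | 42.6 |
| 8.00 | 45.3 | 12.0 | 35.0 | 15.0 | 41.7 |
| 15.0 | 45.7 | 20.0 | 34.1 | 20.0 | 40.4 |

(scatter of a reading: 0.3 percentage points)

- the numbers in the tables scatter by 0.3 percentage points (one standard deviation)
- steps that have been proposed: substrate -> open intermediate; partner -> second intermediate; open intermediate + second intermediate <-> target; 2 second intermediate -> homo product; target <-> isomer of the product

- the flask that comes out highest in amount of target, in percent of the substrate charged, or "all alike" when all lie within 1.5 percentage points (teal / blue / green / all alike)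
- target at the end, in percent of the substrate charged, teal
- target at the end, in percent of the substrate charged, blue
- target at the end, in percent of the substrate charged, green

Sunday's run and Thursday's run looked nearly the same: equal substrate, with twice the partner on Sunday. Yet the target levelled off at 45.7% on Sunday and 35.0% on Thursday. Per mole of partner charged, Sunday's run gave 0.305 mole of target at its plateau and Thursday's 0.467; I called this the capture share φ. In the proposed steps capture is first order in second intermediate and first order in open intermediate, while coupling to homo product is second order in second intermediate, so the rate of coupling against that of capture goes with the concentration of second intermediate over that of open intermediate. With the same substrate charge in both runs, I read Sunday's smaller share as the result of its larger partner charge, which I took to raise the concentration of second intermediate.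

My own reckoning followed from φ. Teal has Sunday's charge, so I expected about 45.7%. Blue receives the same partner over 10 min, so I placed its share between Sunday's and Thursday's, which means target between 45.7% and 70.0%. Green has its partner present from the start while its substrate arrives slowly, so I placed its share below Sunday's and its target below 45.7%.

The forecast named blue, with teal 45.5%, blue 55% and green 14%, reasoning that “feeding partner keeps the second intermediate low while open intermediate is abundant”.

    substrate → open intermediate (k = 0.00503 s⁻¹)
    partner → second intermediate (k = 0.00820 s⁻¹)
    open intermediate + second intermediate ⇌ target (K = 281 M⁻¹, k = 0.691 M⁻¹ s⁻¹)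
    2 second intermediate → homo product (k = 0.253 M⁻¹ s⁻¹)
    target ⇌ isomer of the product (K = 0.392, k = 0.0365 s⁻¹)

Teal gave 45.3%, blue 58.0% and green 22.1%, so blue came out highest, with φ of 0.302, 0.387 and 0.147 in that order. In green, coupling to homo product had 98% of its turnover behind it after 7.50 min, while the making of open intermediate reached the midpoint of its turnover at 7.63 min. The neighbour of green, charged with 0.40 M of substrate and otherwise held as green, ended at 11.5% of its larger charge, which is φ of 0.307.

(The runs are simulated on assumed constants, and the scatter is random.)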